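Atom labels: the lactone ring is O1–C2(=O)–C3–C4–C5. C6 is the ArCH2 carbon on C3 and C7 the ArCH(OH) carbon on C4. The target is read as 3S,4R,7R, with O3 and C7 cis on the lactone ring.
Enabling feature: ring atom C5 carries only hydrogens besides O1 and C4 and sits γ to the C2 carbonyl, so it can exist as a CH3 on C4, within reach of a C2 carboxylate, until the last C–O bond is made.
Cuts: O1–C5 (C–H lactonisation), then C2–C3 (vinyl as latent carboxyl), C3–C6 (benzylic Grignard reagent on a Weinreb amide) and C4–C7 (aldol).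
Forward: the aldol joins C7 to C4–C3, C6 and then C2 are added at C3, and the 1,3-dioxane ring (O3/O7 acetonide) is closed. Vinyl then becomes CO2H, the lactone ring closes last, and two deprotections follow.
Stereochemistry: C4 and C7 come from an Evans syn aldol with the (R)-oxazolidinone. C3 comes from Felkin–Anh addition of vinyl to the O7-silylated ketone, because a chelated vinyl addition would give the C3 epimer. The key step sets nothing new.

Key step: step 11

Assumption: 4-(benzyloxy)-3-methoxybenzaldehyde and 4-(benzyloxy)-3-methoxybenzyl alcohol are taken as catalogue chemicals; each is one K2CO3/BnBr step from vanillin or vanillyl alcohol.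

Step 1
Reactants: 1 4-(benzyloxy)-3-methoxybenzyl alcohol
Product: 2 4-(benzyloxy)-3-methoxybenzyl chloride
Conditions: SOCl2, CH2Cl2, 0 °C; used crude
Reagents that add atoms: thionyl chloride, O=S(Cl)Cl
Why: Chlorination of a benzylic alcohol through its chlorosulfite is a standard substitution that is fast on this electron-rich ring, and no stereocentre is involved.

Step 2
Reactants: 3 (R)-4-benzyl-3-propionyloxazolidin-2-one; 4 4-(benzyloxy)-3-methoxybenzaldehyde
Product: 7 (R)-4-benzyl-3-[(2R,3R)-3-(4-benzyloxy-3-methoxyphenyl)-3-hydroxy-2-methylpropanoyl]oxazolidin-2-one, via boron enolate 5 (not isolated), via boron aldolate 6 (not isolated)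
Conditions: Bu2BOTf, Et3N, CH2Cl2, −78 to 0 °C; 4, −78 to 0 °C; H2O2, MeOH, pH 7 buffer, 0 °C
Reagents that add atoms: none
Why: Evans syn aldol, in which soft enolisation gives the Z enolate 5 and a Zimmerman–Traxler chair on the face away from the auxiliary benzyl group lets the (R)-auxiliary set C4 and C7 together as the (2R,3R) syn pair.

Step 3
Reactants: 7 aldol adduct
Product: 8 (2R,3R)-3-[4-(benzyloxy)-3-methoxyphenyl]-3-hydroxy-N-methoxy-N,2-dimethylpropanamide
Conditions: AlMe3, MeONHMe·HCl, CH2Cl2, −10 °C to rt; Rochelle salt work-up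
Reagents that add atoms: N,O-dimethylhydroxylamine hydrochloride, CNOC.Cl
Why: Weinreb transamidation with the aluminium amide attacks the exocyclic imide carbonyl, is helped by the aluminium alkoxide of the free C7 hydroxyl, and is known to leave the α-centre C4 unepimerised.

Step 4
Reactants: 8 hydroxy Weinreb amide
Product: 9 (2R,3R)-3-[4-(benzyloxy)-3-methoxyphenyl]-3-[(tert-butyldimethylsilyl)oxy]-N-methoxy-N,2-dimethylpropanamide
Conditions: TBSOTf, 2,6-lutidine, CH2Cl2, 0 °C
Reagents that add atoms: tert-butyldimethylsilyl triflate, CC(C)(C)[Si](C)(C)OS(=O)(=O)C(F)(F)F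
Why: Silylation of a secondary benzylic alcohol with a silyl triflate and a hindered base is routine, and the bulky, weakly basic OTBS group is chosen because it cannot chelate magnesium or cerium in step 6.

Step 5
Reactants: 2 4-(benzyloxy)-3-methoxybenzyl chloride; 9 silylated Weinreb amide
Product: 12 (3R,4R)-1,4-bis[4-(benzyloxy)-3-methoxyphenyl]-4-[(tert-butyldimethylsilyl)oxy]-3-methylbutan-2-one, via Grignard reagent 10 (not isolated), via tetrahedral adduct 11 (not isolated)
Conditions: Mg turnings (excess), 2-MeTHF, 0 °C, slow addition of 2; then 9, THF, −10 to 0 °C; aq. NH4Cl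
Reagents that add atoms: none
Why: Weinreb ketone synthesis, in which slow addition to excess magnesium keeps Wurtz coupling of 10 low, the chelated adduct 11 survives until the quench so that only one addition occurs, and C4 is not enolised.

Step 6
Reactants: 12 benzyl ketone; 13 vinylmagnesium bromide
Product: 15 (3R,4R,5R)-5-[4-(benzyloxy)-3-methoxyphenyl]-3-[4-(benzyloxy)-3-methoxybenzyl]-5-[(tert-butyldimethylsilyl)oxy]-4-methylpent-1-en-3-ol, via vinylcerium dichloride 14 (not isolated)
Conditions: CeCl3 (dried), THF; 13, −78 °C; then 12, −78 °C; aq. NH4Cl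
Reagents that add atoms: none
Why: Organocerium (Imamoto) 1,2-addition suppresses enolisation of the acidic benzyl ketone, and with a non-chelating silyl ether the Felkin–Anh model applies, so vinyl enters anti to the large CH(OTBS)Ar group and past C4–H and sets C3 with vinyl and the C4 methyl on the same side of the later dioxane ring.

Step 7
Reactants: 15 silylated carbinol
Product: 16 (1R,2R,3R)-1-[4-(benzyloxy)-3-methoxyphenyl]-3-[4-(benzyloxy)-3-methoxybenzyl]-2-methylpent-4-ene-1,3-diol
Conditions: Bu4NF, THF, 0 °C to rt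
Reagents that add atoms: none
Why: Fluoride-induced desilylation works without acid and so spares both the ionisable C7 benzylic position and the tertiary allylic alcohol.

Step 8
Reactants: 16 diol
Product: 17 (4R,5R,6R)-4-[4-(benzyloxy)-3-methoxybenzyl]-6-[4-(benzyloxy)-3-methoxyphenyl]-4-ethenyl-2,2,5-trimethyl-1,3-dioxane
Conditions: 2-methoxypropene, PPTS (cat.), CH2Cl2, 0 °C to rt
Reagents that add atoms: 2-methoxypropene, C=C(C)OC
Why: Acid-catalysed acetalisation of a 1,3-diol with an enol ether runs under very mild PPTS catalysis even when one hydroxyl is tertiary, closes the dioxane ring and breaks no bond at a stereocentre.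

Step 9
Reactants: 17 vinyl acetonide
Product: 19 (4S,5R,6R)-4-[4-(benzyloxy)-3-methoxybenzyl]-6-[4-(benzyloxy)-3-methoxyphenyl]-2,2,5-trimethyl-1,3-dioxane-4-carbaldehyde, via vicinal diol 18 (not isolated)
Conditions: OsO4 (cat.), NaIO4, 2,6-lutidine, dioxane/H2O, rt
Reagents that add atoms: osmium tetroxide, O=[Os](=O)(=O)=O; sodium periodate, [Na+].[O-]I(=O)(=O)=O
Why: Lemieux–Johnson cleavage dihydroxylates the only alkene to 18 and splits it in the same flask, spares the two electron-rich arenes that ozone could attack, and is buffered by 2,6-lutidine for the sake of the acetonide.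

Step 10
Reactants: 19 aldehyde
Product: 20 (4S,5R,6R)-4-[4-(benzyloxy)-3-methoxybenzyl]-6-[4-(benzyloxy)-3-methoxyphenyl]-2,2,5-trimethyl-1,3-dioxane-4-carboxylic acid
Conditions: NaClO2, NaH2PO4, 2-methyl-2-butene, tBuOH/H2O, rt
Reagents that add atoms: sodium chlorite, [Na+].[O-]Cl=O
Why: Pinnick oxidation turns the hindered, non-enolisable aldehyde into the acid under a mild phosphate buffer, and 2-methyl-2-butene traps hypochlorous acid before it can chlorinate the arenes.

Step 11
Reactants: 20 acetonide acid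
Product: 22 (4R,4aR,7aS)-7a-[4-(benzyloxy)-3-methoxybenzyl]-4-[4-(benzyloxy)-3-methoxyphenyl]-2,2-dimethyltetrahydro-7H-furo[3,4-d][1,3]dioxin-7-one (lactone acetonide; C3 S and C4 R and C7 R), via palladacycle 21 (not isolated)
Conditions: Pd(OAc)2 (10 mol %), N-acetylglycine (20 mol %), CsHCO3 (0.5 equiv), tBuOOH (5.5 M in decane, 2 equiv), (CF3)2CHOH, 60 °C
Reagents that add atoms: none
Why: Proposed new method: the carboxylate of 20 binds Pd(OAc)2 carrying N-acetylglycine, the ligand acetamide takes the proton in a concerted metalation–deprotonation of a C5–H bond to give the six-membered palladacycle 21 (Pd, O, C2, C3, C4, C5), tBuOOH raises the metal from divalent to tetravalent palladium, and C–O reductive elimination joins the carboxylate oxygen O1 to C5. The nearest precedent in type is the γ-methyl C–H lactonisation of plain aliphatic acids with a fully substituted α-carbon, run with Pd(OAc)2, an enabling ligand and a peroxide; an α-oxygenated acid flanked by electron-rich benzylic groups lies outside it. The one ring closed is the five-membered lactone O1–C2–C3–C4–C5, formed in a 5-exo-tet sense as the tethered carboxylate displaces palladium from C5, and it comes out cis-fused to the dioxane ring. No stereocentre is created, and C3, C4 and C7 keep their configuration because none of their bonds is broken. The step needs the methyl C–H bonds to react before C6–H, C4–H, C7–H and the ortho C–H bonds of the C6 aryl ring: this kind of metalation prefers primary C–H bonds, the quaternary C3 and the dioxane ring hold CO2H and CH3 cis and gauche, C4–H and C7–H lie on the opposite ring face, and a ligand with a five-membered chelate is matched to a six-membered palladacycle rather than to the five-membered one (C6–H) or the seven-membered one (ortho C–H). The acetonide also shields the α-hydroxy acid from oxidative decarboxylation and keeps O7 from lactonising on C2, while bicarbonate and water-free tBuOOH keep the medium from opening it.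

Step 12
Reactants: 22 lactone acetonide
Product: 23 (3S,4R)-3-[4-(benzyloxy)-3-methoxybenzyl]-4-{(R)-[4-(benzyloxy)-3-methoxyphenyl](hydroxy)methyl}-3-hydroxydihydrofuran-2(3H)-one
Conditions: AcOH/H2O (4:1), 40 °C
Reagents that add atoms: none
Why: Acetal hydrolysis in a weak aqueous acid runs through the O–CMe2 oxocarbenium ion, so the C3–O and C7–O bonds stay intact and both configurations are retained, and the low acidity and temperature are meant to avoid ionisation at C7 and acyl shift to O7.

Step 13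
Reactants: 23 di-O-benzyl lactone diol
Product: 24 (3S,4R)-3-hydroxy-4-[(R)-hydroxy(4-hydroxy-3-methoxyphenyl)methyl]-3-(4-hydroxy-3-methoxybenzyl)dihydrofuran-2(3H)-one (target)
Conditions: H2 (1 atm), Pd/C (10 %), EtOAc, rt; stopped after uptake of 2 equiv H2
Reagents that add atoms: none
Why: Hydrogenolysis of aryl benzyl ethers over Pd/C in neutral ethyl acetate is much faster than that of a secondary benzylic alcohol, so C7–OH, the lactone and all three stereocentres should remain untouched.

Compound list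
1 | 4-(benzyloxy)-3-methoxybenzyl alcohol | COc1cc(CO)ccc1OCc1ccccc1 | starting material
2 | 4-(benzyloxy)-3-methoxybenzyl chloride | COc1cc(CCl)ccc1OCc1ccccc1 | intermediate
3 | (R)-4-benzyl-3-propionyloxazolidin-2-one | CCC(=O)N1[C@H](Cc2ccccc2)COC1=O | starting material
4 | 4-(benzyloxy)-3-methoxybenzaldehyde | COc1cc(C=O)ccc1OCc1ccccc1 | starting material
5 | (Z)-dibutylboron enolate of 3 | C/C=C(\OB(CCCC)CCCC)N1[C@H](Cc2ccccc2)COC1=O | intermediate
6 | dibutylboron aldolate of 7 | C[C@H]([C@@H](OB(CCCC)CCCC)c1ccc(OCc2ccccc2)c(OC)c1)C(=O)N1[C@H](Cc2ccccc2)COC1=O | intermediate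
7 | (R)-4-benzyl-3-[(2R,3R)-3-(4-benzyloxy-3-methoxyphenyl)-3-hydroxy-2-methylpropanoyl]oxazolidin-2-one | C[C@H]([C@@H](O)c1ccc(OCc2ccccc2)c(OC)c1)C(=O)N1[C@H](Cc2ccccc2)COC1=O | intermediate
8 | (2R,3R)-3-[4-(benzyloxy)-3-methoxyphenyl]-3-hydroxy-N-methoxy-N,2-dimethylpropanamide | C[C@H]([C@@H](O)c1ccc(OCc2ccccc2)c(OC)c1)C(=O)N(C)OC | intermediate
9 | TBS ether of 8, (2R,3R) | C[C@H]([C@@H](O[Si](C)(C)C(C)(C)C)c1ccc(OCc2ccccc2)c(OC)c1)C(=O)N(C)OC | intermediate
10 | [4-(benzyloxy)-3-methoxybenzyl]magnesium chloride | COc1cc(C[Mg]Cl)ccc1OCc1ccccc1 | intermediate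
11 | tetrahedral magnesium adduct of 9 and 10 (new centre undefined) | C[C@H]([C@@H](O[Si](C)(C)C(C)(C)C)c1ccc(OCc2ccccc2)c(OC)c1)C(O[Mg]Cl)(Cc1ccc(OCc2ccccc2)c(OC)c1)N(C)OC | intermediate
12 | (3R,4R)-1,4-bis[4-(benzyloxy)-3-methoxyphenyl]-4-[(tert-butyldimethylsilyl)oxy]-3-methylbutan-2-one | C[C@H]([C@@H](O[Si](C)(C)C(C)(C)C)c1ccc(OCc2ccccc2)c(OC)c1)C(=O)Cc1ccc(OCc2ccccc2)c(OC)c1 | intermediate
13 | vinylmagnesium bromide | C=C[Mg]Br | starting material
14 | vinylcerium dichloride | C=C[Ce](Cl)Cl | intermediate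
15 | (3R,4R,5R)-5-[4-(benzyloxy)-3-methoxyphenyl]-3-[4-(benzyloxy)-3-methoxybenzyl]-5-[(tert-butyldimethylsilyl)oxy]-4-methylpent-1-en-3-ol | C=C[C@](O)(Cc1ccc(OCc2ccccc2)c(OC)c1)[C@H](C)[C@@H](O[Si](C)(C)C(C)(C)C)c1ccc(OCc2ccccc2)c(OC)c1 | intermediate
16 | (1R,2R,3R)-1-[4-(benzyloxy)-3-methoxyphenyl]-3-[4-(benzyloxy)-3-methoxybenzyl]-2-methylpent-4-ene-1,3-diol | C=C[C@](O)(Cc1ccc(OCc2ccccc2)c(OC)c1)[C@H](C)[C@@H](O)c1ccc(OCc2ccccc2)c(OC)c1 | intermediate
17 | (4R,5R,6R)-4-[4-(benzyloxy)-3-methoxybenzyl]-6-[4-(benzyloxy)-3-methoxyphenyl]-4-ethenyl-2,2,5-trimethyl-1,3-dioxane | C=C[C@@]1(Cc2ccc(OCc3ccccc3)c(OC)c2)OC(C)(C)O[C@@H](c2ccc(OCc3ccccc3)c(OC)c2)[C@H]1C | intermediate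
18 | 1-[(4S,5R,6R)-dioxan-4-yl]ethane-1,2-diol from 17 (carbinol centre undefined) | OCC(O)[C@@]1(Cc2ccc(OCc3ccccc3)c(OC)c2)OC(C)(C)O[C@@H](c2ccc(OCc3ccccc3)c(OC)c2)[C@H]1C | intermediate
19 | (4S,5R,6R)-4-[4-(benzyloxy)-3-methoxybenzyl]-6-[4-(benzyloxy)-3-methoxyphenyl]-2,2,5-trimethyl-1,3-dioxane-4-carbaldehyde | O=C[C@@]1(Cc2ccc(OCc3ccccc3)c(OC)c2)OC(C)(C)O[C@@H](c2ccc(OCc3ccccc3)c(OC)c2)[C@H]1C | intermediate
20 | (4S,5R,6R)-4-[4-(benzyloxy)-3-methoxybenzyl]-6-[4-(benzyloxy)-3-methoxyphenyl]-2,2,5-trimethyl-1,3-dioxane-4-carboxylic acid | OC(=O)[C@@]1(Cc2ccc(OCc3ccccc3)c(OC)c2)OC(C)(C)O[C@@H](c2ccc(OCc3ccccc3)c(OC)c2)[C@H]1C | intermediate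
21 | six-membered palladacycle Pd–O–C2–C3–C4–C5 from 20 (other ligands omitted) | [Pd]2OC(=O)[C@@]1(Cc3ccc(OCc4ccccc4)c(OC)c3)OC(C)(C)O[C@@H](c3ccc(OCc4ccccc4)c(OC)c3)[C@H]1C2 | intermediate
22 | (4R,4aR,7aS)-7a-[4-(benzyloxy)-3-methoxybenzyl]-4-[4-(benzyloxy)-3-methoxyphenyl]-2,2-dimethyltetrahydro-7H-furo[3,4-d][1,3]dioxin-7-one | COc1cc(C[C@]23OC(C)(C)O[C@@H](c4ccc(OCc5ccccc5)c(OC)c4)[C@H]2COC3=O)ccc1OCc1ccccc1 | intermediate
23 | (3S,4R)-3-[4-(benzyloxy)-3-methoxybenzyl]-4-{(R)-[4-(benzyloxy)-3-methoxyphenyl](hydroxy)methyl}-3-hydroxydihydrofuran-2(3H)-one | COc1cc(C[C@@]2(O)C(=O)OC[C@@H]2[C@@H](O)c2ccc(OCc3ccccc3)c(OC)c2)ccc1OCc1ccccc1 | intermediate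
24 | (3S,4R)-3-hydroxy-4-[(R)-hydroxy(4-hydroxy-3-methoxyphenyl)methyl]-3-(4-hydroxy-3-methoxybenzyl)dihydrofuran-2(3H)-one | COc1cc(C[C@@]2(O)C(=O)OC[C@@H]2[C@@H](O)c2ccc(O)c(OC)c2)ccc1O | target

Total step count: 13.
Longest linear sequence: 12 (steps 2 to 13, from 3 and 4); step 1 lies on the side branch.

Steps most likely to fail

**Step 11.**
- What may go wrong:
  - palladation at the ortho position of the C6 aryl ring or at C6–H instead of the methyl group;
  - peroxide-driven oxidation at the benzyl ether CH2 groups;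
  - oxidative loss of CO2 from the α-alkoxy acid;
  - solvolytic opening of the C7–O bond in the ionising solvent.
- The fallback brings C5 in already oxygenated and closes the lactone by ordinary acylation. It sets out from aldehyde 4 and comes back at target 24.
- (R)-4-Benzyloxazolidin-2-one is N-acylated (n-BuLi, 3-(benzyloxy)propanoyl chloride) to the imide F1.
- The boron-mediated syn aldol of F1 with 4 under the conditions of step 2 should give the C5-benzyloxy aldol adduct F2. A covalent boron enolate is expected to resist β-elimination at −78 °C.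
- Transamidation as in step 3 gives the Weinreb amide F3, silylation as in step 4 the TBS ether F4, and Grignard reagent 10 as in step 5 the ketone F5.
- Vinylcerium 14 adds as in step 6 to give the carbinol F6. A chelate through the C5 benzyloxy oxygen would expose the same face as the Felkin–Anh model.
- Ozonolysis with Me2S work-up gives the α-hydroxy aldehyde F7. Periodate is avoided because the tertiary alcohol is free.
- Pinnick oxidation gives the α-hydroxy acid F8, in which O7 stays silylated so that it cannot lactonise on C2.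
- Hydrogenolysis (H2, Pd/C, EtOAc) removes all three benzyl groups to the trihydroxy acid F9. This closes O1 onto C2 in the same flask to give the 7-O-TBS lactone F10.
- HF·pyridine in THF/pyridine then releases 24.

**Step 6.**
- What may go wrong: poor facial selectivity, because the polar effect of the C7–O bond opposes the Felkin–Anh preference, or return of ketone through enolisation.
- The fallback reverses the order in which the two C3 substituents arrive, so that chelation works for the route. It sets out from hydroxy amide 8 and comes back at diol 16.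
- Excess 13 (THF, 0 °C, inverse quench into cold acid) gives the β-hydroxy vinyl ketone F11, which is used at once.
- Excess Grignard reagent 10 in CH2Cl2/2-MeTHF at −78 °C first forms the O7 magnesium alkoxide, which ties O7 and the carbonyl oxygen into a six-membered chelate.
- The benzyl group then adds 1,2 from the face opposite the C4 methyl and C7 aryl groups. This gives 16 directly and makes steps 4 and 7 unnecessary.

**Step 12.**
- What may go wrong: acid-induced ionisation at C7 followed by epimerisation or Friedel–Crafts closure onto the C6 aryl ring, and acyl shift of the lactone to O7.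
- The fallback replaces the acid-labile acetal by a fluoride-labile ring. It sets out from diol 16 and comes back at 23.
- tBu2Si(OTf)2 and 2,6-lutidine in CH2Cl2 give the di-tert-butylsilylene alkene F12.
- The conditions of steps 9 and 10 give the silylene aldehyde F13 and the silylene acid F14.
- The lactonisation of step 11 gives the silylene lactone F15.
- HF·pyridine buffered with pyridine in THF at 0 °C frees O3 and O7 without a Brønsted acid strong enough to ionise C7.

Further compounds
F1 | step 11 | (R)-4-benzyl-3-[3-(benzyloxy)propanoyl]oxazolidin-2-one | O=C(CCOCc1ccccc1)N1[C@H](Cc2ccccc2)COC1=O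
F2 | step 11 | syn aldol adduct, analogue of 7 with CH2OBn on C4 | C(OCc1ccccc1)[C@H]([C@@H](O)c1ccc(OCc2ccccc2)c(OC)c1)C(=O)N1[C@H](Cc2ccccc2)COC1=O
F3 | step 11 | Weinreb amide, analogue of 8 with CH2OBn on C4 | C(OCc1ccccc1)[C@H]([C@@H](O)c1ccc(OCc2ccccc2)c(OC)c1)C(=O)N(C)OC
F4 | step 11 | TBS ether, analogue of 9 with CH2OBn on C4 | C(OCc1ccccc1)[C@H]([C@@H](O[Si](C)(C)C(C)(C)C)c1ccc(OCc2ccccc2)c(OC)c1)C(=O)N(C)OC
F5 | step 11 | ketone, analogue of 12 with CH2OBn on C4 | C(OCc1ccccc1)[C@H]([C@@H](O[Si](C)(C)C(C)(C)C)c1ccc(OCc2ccccc2)c(OC)c1)C(=O)Cc1ccc(OCc2ccccc2)c(OC)c1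
F6 | step 11 | vinyl carbinol, analogue of 15 with CH2OBn on C4 | C=C[C@](O)(Cc1ccc(OCc2ccccc2)c(OC)c1)[C@H](COCc1ccccc1)[C@@H](O[Si](C)(C)C(C)(C)C)c1ccc(OCc2ccccc2)c(OC)c1
F7 | step 11 | α-hydroxy aldehyde from F6 | O=C[C@](O)(Cc1ccc(OCc2ccccc2)c(OC)c1)[C@H](COCc1ccccc1)[C@@H](O[Si](C)(C)C(C)(C)C)c1ccc(OCc2ccccc2)c(OC)c1
F8 | step 11 | α-hydroxy acid from F7 | OC(=O)[C@](O)(Cc1ccc(OCc2ccccc2)c(OC)c1)[C@H](COCc1ccccc1)[C@@H](O[Si](C)(C)C(C)(C)C)c1ccc(OCc2ccccc2)c(OC)c1
F9 | step 11 | debenzylated trihydroxy acid, O7 silylated | OC(=O)[C@](O)(Cc1ccc(O)c(OC)c1)[C@H](CO)[C@@H](O[Si](C)(C)C(C)(C)C)c1ccc(O)c(OC)c1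
F10 | step 11 | 7-O-TBS ether of 24 | COc1cc(C[C@@]2(O)C(=O)OC[C@@H]2[C@@H](O[Si](C)(C)C(C)(C)C)c2ccc(O)c(OC)c2)ccc1O
F11 | step 6 | (4R,5R)-5-[4-(benzyloxy)-3-methoxyphenyl]-5-hydroxy-4-methylpent-1-en-3-one | C=CC(=O)[C@H](C)[C@@H](O)c1ccc(OCc2ccccc2)c(OC)c1
F12 | step 12 | di-tert-butylsilylene analogue of 17 | C=C[C@@]1(Cc2ccc(OCc3ccccc3)c(OC)c2)O[Si](C(C)(C)C)(C(C)(C)C)O[C@@H](c2ccc(OCc3ccccc3)c(OC)c2)[C@H]1C
F13 | step 12 | di-tert-butylsilylene analogue of 19 | O=C[C@@]1(Cc2ccc(OCc3ccccc3)c(OC)c2)O[Si](C(C)(C)C)(C(C)(C)C)O[C@@H](c2ccc(OCc3ccccc3)c(OC)c2)[C@H]1C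
F14 | step 12 | di-tert-butylsilylene analogue of 20 | OC(=O)[C@@]1(Cc2ccc(OCc3ccccc3)c(OC)c2)O[Si](C(C)(C)C)(C(C)(C)C)O[C@@H](c2ccc(OCc3ccccc3)c(OC)c2)[C@H]1C
F15 | step 12 | di-tert-butylsilylene analogue of 22 | COc1cc(C[C@]23O[Si](C(C)(C)C)(C(C)(C)C)O[C@@H](c4ccc(OCc5ccccc5)c(OC)c4)[C@H]2COC3=O)ccc1OCc1ccccc1
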